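**Retrosynthetic overview**

- Feature: counting the diterpenoid chain from the benzylic CH2 (C1), the tetrasubstituted ring alkene is C2=C3 (methyl on C3) and C7 is the ring quaternary carbon. C1 is therefore both benzylic and allylic, and the aryl–C1 bond inside the 16-membered lactone ring is an allyl–aryl bond whose allyl unit C1–C2–C3 has one primary and one fully substituted end.
- Key disconnection: aryl–C1, made last by zerovalent-palladium coupling of a C1 allylic methyl carbonate with the ortho pinacolboronate of the aryl ester (36 → 37). This closes the macrocycle far from the hindered C15 ester; desilylation then gives the target.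
- 36 comes from tertiary alcohol 29 and borylated acid 33 (aroyl triflate esterification). C14–Br comes from Shi epoxidation and bromide opening of a prenyl end installed by cross-metathesis. C10–Br/C11–OH come from Sharpless epoxidation and titanium-directed bromide opening; C12–C13 comes from allyl cuprate opening of a terminal epoxide.
- The cyclohexene ring is built first: CBS desymmetrisation of 2-allyl-2-methylcyclohexane-1,3-dione sets C7 and C6, Appel inversion gives C6–Br, and α-methylation, enol triflate formation and carbonylation give the C2=C3 enoate. The ring alkene stays electron-poor until every oxidation and bromination is done.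
- Ring order: carbocycle (steps 1–5, 10), arene bought in, 16-membered macrocycle (step 24).

Key step: step 24

Remark on the chemistry: names use the terpenoid numbering above (C6 Br, C7 quaternary, C10 Br, C11 O, C14 Br, C15 O; target = 6S,7S,10R,11S,14R). The phenol is carried as a triisopropylsilyl ether rather than a tert-butyldimethylsilyl ether because the key step releases methoxide. C1 is carried as a methyl ester, not an aldehyde, until after the last oxidation.

**Route**

Step 1
Reactants: 1 2-methylcyclohexane-1,3-dione; 2 allyl bromide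
Product: 3 2-allyl-2-methylcyclohexane-1,3-dione
Conditions: 1 M aq. NaOH, rt
Reagents that add atoms: none
Why: C-alkylation of the stabilised dione enolate with an allylic halide (SN2) should give the quaternary, still prochiral, 2,2-disubstituted dione.

Step 2
Reactants: 3 2-allyl-2-methylcyclohexane-1,3-dione
Product: 4 (2R,3R)-2-allyl-3-hydroxy-2-methylcyclohexan-1-one
Conditions: (S)-2-methyl-CBS-oxazaborolidine (0.2 equiv), catecholborane (1.2 equiv), toluene, −78 °C
Reagents that add atoms: none
Why: Corey–Bakshi–Shibata reduction should desymmetrise the dione, the (S)-catalyst giving the 3R carbinol of a ketone flanked by a quaternary (large) and a methylene (small) carbon and hydride entering anti to the allyl group, so that OH ends cis to allyl and the quaternary carbon becomes 2R.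

Step 3
Reactants: 4 (2R,3R)-2-allyl-3-hydroxy-2-methylcyclohexan-1-one
Product: 5 (2S,3S)-2-allyl-3-bromo-2-methylcyclohexan-1-one
Conditions: CBr4, PPh3, toluene, 0 → 60 °C
Reagents that add atoms: tetrabromomethane, BrC(Br)(Br)Br
Why: In the Appel reaction bromide should displace the alkoxyphosphonium group by SN2 with inversion, placing bromine cis to the methyl group as in the target (3S), while the β-carbonyl disfavours ionisation and the quaternary carbon offers no hydrogen for elimination toward the ketone.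

Step 4
Reactants: 5 (2S,3S)-2-allyl-3-bromo-2-methylcyclohexan-1-one
Product: 7 (2S,3S)-2-allyl-3-bromo-2,6-dimethylcyclohexan-1-one (both C6 epimers), via lithium enolate 6 (not isolated)
Conditions: LiN(iPr)2, THF, −78 °C; then MeI, DMPU, −78 → −40 °C
Reagents that add atoms: iodomethane, CI
Why: Kinetic enolate alkylation can occur only on the methylene side because the other α-carbon is quaternary, and the new C6 centre need not be controlled since it becomes sp2 in the next step.

Step 5
Reactants: 7 (2S,3S)-2-allyl-3-bromo-2,6-dimethylcyclohexan-1-one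
Product: 9 (5S,6S)-6-allyl-5-bromo-2,6-dimethylcyclohex-1-en-1-yl trifluoromethanesulfonate, via potassium enolate 8 (not isolated)
Conditions: KN(SiMe3)2, THF, −78 → −40 °C; then PhNTf2, −78 → 0 °C
Reagents that add atoms: N-phenylbis(trifluoromethanesulfonimide), O=S(=O)(N(c1ccccc1)S(=O)(=O)C(F)(F)F)C(F)(F)F
Why: Enolisation is possible only toward the methyl-bearing carbon, so O-sulfonylation of the enolate should give the tetrasubstituted enol triflate (the future C2=C3 alkene) as a single regioisomer.

Step 6
Reactants: 9 (5S,6S)-6-allyl-5-bromo-2,6-dimethylcyclohex-1-en-1-yl trifluoromethanesulfonate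
Product: 11 (5S,6S)-5-bromo-6-(3-hydroxypropyl)-2,6-dimethylcyclohex-1-en-1-yl trifluoromethanesulfonate, via B-alkyl-9-BBN adduct 10 (not isolated)
Conditions: 9-BBN-H (1.3 equiv), THF, 0 °C → rt; then NaBO3·4H2O, H2O, rt
Reagents that add atoms: sodium perborate tetrahydrate (NaBO3·4H2O), [Na+].[Na+].O[B-]1(O)OO[B-](O)(O)OO1
Why: Anti-Markovnikov hydroboration–oxidation should touch only the terminal alkene, the tetrasubstituted enol triflate being inert to the bulky borane and stable to the mild perborate oxidation.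

Step 7
Reactants: 11 (5S,6S)-5-bromo-6-(3-hydroxypropyl)-2,6-dimethylcyclohex-1-en-1-yl trifluoromethanesulfonate
Product: 12 (5S,6S)-5-bromo-2,6-dimethyl-6-(3-oxopropyl)cyclohex-1-en-1-yl trifluoromethanesulfonate
Conditions: Dess–Martin periodinane, NaHCO3, CH2Cl2, 0 °C → rt
Reagents that add atoms: none
Why: Dess–Martin oxidation should convert the primary alcohol into the C10 aldehyde under buffered, non-basic conditions that leave triflate and bromide alone.

Step 8
Reactants: 12 (5S,6S)-5-bromo-2,6-dimethyl-6-(3-oxopropyl)cyclohex-1-en-1-yl trifluoromethanesulfonate; 13 ethyl 2-(triphenylphosphoranylidene)propanoate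
Product: 14 ethyl (E)-5-[(1S,6S)-6-bromo-1,3-dimethyl-2-(trifluoromethanesulfonyloxy)cyclohex-2-en-1-yl]-2-methylpent-2-enoate
Conditions: CH2Cl2, rt → 40 °C
Reagents that add atoms: none
Why: Wittig olefination with the α-methyl stabilised ylide should give the E trisubstituted C10=C11 alkene, the geometry that later fixes the anti relation of C10–Br and C11–OH.

Step 9
Reactants: 14 ethyl (E)-5-[(1S,6S)-6-bromo-1,3-dimethyl-2-(trifluoromethanesulfonyloxy)cyclohex-2-en-1-yl]-2-methylpent-2-enoate
Product: 15 (5S,6S)-5-bromo-6-[(E)-5-hydroxy-4-methylpent-3-en-1-yl]-2,6-dimethylcyclohex-1-en-1-yl trifluoromethanesulfonate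
Conditions: i-Bu2AlH (2.5 equiv), CH2Cl2, −78 °C; aq. KNaC4H4O6
Reagents that add atoms: none
Why: 1,2-Reduction of the enoate by the aluminium hydride should give the allylic alcohol (C12–OH) while the enol triflate and the alkyl bromide are untouched at low temperature.

Step 10
Reactants: 15 (5S,6S)-5-bromo-6-[(E)-5-hydroxy-4-methylpent-3-en-1-yl]-2,6-dimethylcyclohex-1-en-1-yl trifluoromethanesulfonate
Product: 16 methyl (5S,6S)-5-bromo-6-[(E)-5-hydroxy-4-methylpent-3-en-1-yl]-2,6-dimethylcyclohex-1-ene-1-carboxylate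
Conditions: Pd(OAc)2 (5 mol %), dppp (6 mol %), Et3N, CO (1 atm), MeOH/DMF, 60 °C
Reagents that add atoms: carbon monoxide, [C-]#[O+]; methanol, CO
Why: Palladium-catalysed methoxycarbonylation of the enol triflate (oxidative addition, CO insertion, methanolysis) should install C1 as an ester that keeps the C2=C3 alkene electron-poor, and no pendant terminal alkene remains to intercept the acylpalladium species.

Step 11
Reactants: 16 methyl (5S,6S)-5-bromo-6-[(E)-5-hydroxy-4-methylpent-3-en-1-yl]-2,6-dimethylcyclohex-1-ene-1-carboxylate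
Product: 17 methyl (5S,6S)-5-bromo-6-{2-[(2S,3S)-3-(hydroxymethyl)-3-methyloxiran-2-yl]ethyl}-2,6-dimethylcyclohex-1-ene-1-carboxylate
Conditions: Ti(OiPr)4 (0.2 equiv), L-(+)-diisopropyl tartrate (0.24 equiv), t-BuOOH, 4 Å molecular sieves, CH2Cl2, −20 °C
Reagents that add atoms: tert-butyl hydroperoxide, CC(C)(C)OO
Why: Sharpless asymmetric epoxidation with the L-(+)-tartrate should give the (2S,3S)-epoxy alcohol from this E-2-methyl allylic alcohol, which sets C10 and C11 (10S,11S) under reagent control and leaves the conjugated ring alkene alone.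

Step 12
Reactants: 17 methyl (5S,6S)-5-bromo-6-{2-[(2S,3S)-3-(hydroxymethyl)-3-methyloxiran-2-yl]ethyl}-2,6-dimethylcyclohex-1-ene-1-carboxylate
Product: 18 methyl (5S,6S)-5-bromo-6-[(3R,4S)-3-bromo-4,5-dihydroxy-4-methylpentyl]-2,6-dimethylcyclohex-1-ene-1-carboxylate
Conditions: Ti(OiPr)4 (1.5 equiv), Br2 (1.1 equiv), CH2Cl2, 0 °C; aq. tartaric acid
Reagents that add atoms: bromine, BrBr
Why: In the titanium-mediated opening of a 2,3-epoxy alcohol the chelated epoxy alkoxide should be attacked by bromide at the distal carbon C10 with inversion (10R), while the C11–O bond is untouched (11S), giving the anti bromohydrin of the target.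

Step 13
Reactants: 18 methyl (5S,6S)-5-bromo-6-[(3R,4S)-3-bromo-4,5-dihydroxy-4-methylpentyl]-2,6-dimethylcyclohex-1-ene-1-carboxylate
Product: 20 methyl (5S,6S)-5-bromo-6-{(3R)-3-bromo-3-[(2S)-2-methyloxiran-2-yl]propyl}-2,6-dimethylcyclohex-1-ene-1-carboxylate, via primary triflate 19 (not isolated)
Conditions: Tf2O (1.05 equiv), 2,6-lutidine, CH2Cl2, −78 → 0 °C
Reagents that add atoms: none
Why: Selective sulfonylation of the primary hydroxyl followed by 3-exo-tet Williamson closure by the tertiary hydroxyl should give the C11–C12 epoxide, because triflate is a far better leaving group than the neighbouring C10 bromide and no bond to C11 is broken.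

Step 14
Reactants: 20 methyl (5S,6S)-5-bromo-6-{(3R)-3-bromo-3-[(2S)-2-methyloxiran-2-yl]propyl}-2,6-dimethylcyclohex-1-ene-1-carboxylate; 21 allylmagnesium bromide
Product: 22 methyl (5S,6S)-5-bromo-6-[(3R,4S)-3-bromo-4-hydroxy-4-methyloct-7-en-1-yl]-2,6-dimethylcyclohex-1-ene-1-carboxylate
Conditions: CuI (0.15 equiv), THF, −78 → −40 °C; sat. aq. NH4Cl at −40 °C
Reagents that add atoms: none
Why: Copper-catalysed Grignard opening of the 2,2-disubstituted epoxide at its CH2 terminus (SN2, as with epihalohydrins) should form the C12–C13 bond, and the low temperature keeps the magnesium alkoxide from displacing the C10 bromide and the hindered ring ester from being attacked.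

Step 15
Reactants: 22 methyl (5S,6S)-5-bromo-6-[(3R,4S)-3-bromo-4-hydroxy-4-methyloct-7-en-1-yl]-2,6-dimethylcyclohex-1-ene-1-carboxylate
Product: 23 methyl (5S,6S)-5-bromo-6-[(3R,4S)-3-bromo-4-methyl-4-(triethylsilyloxy)oct-7-en-1-yl]-2,6-dimethylcyclohex-1-ene-1-carboxylate
Conditions: Et3SiOTf, 2,6-lutidine, CH2Cl2, −78 → 0 °C
Reagents that add atoms: triethylsilyl trifluoromethanesulfonate, CC[Si](CC)(CC)OS(=O)(=O)C(F)(F)F
Why: Silylation of the tertiary alcohol with the silyl triflate should block the C11 oxygen against epoxide closure onto C10 and against cycloetherification onto C14–C15 in the later steps.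

Step 16
Reactants: 23 methyl (5S,6S)-5-bromo-6-[(3R,4S)-3-bromo-4-methyl-4-(triethylsilyloxy)oct-7-en-1-yl]-2,6-dimethylcyclohex-1-ene-1-carboxylate; 24 2-methylbut-2-ene
Product: 25 methyl (5S,6S)-5-bromo-6-[(3R,4S)-3-bromo-4,8-dimethyl-4-(triethylsilyloxy)non-7-en-1-yl]-2,6-dimethylcyclohex-1-ene-1-carboxylate
Conditions: second-generation Grubbs catalyst RuCl2(=CHPh)(H2IMes)(PCy3) (5 mol %), 24 as co-solvent, CH2Cl2, 40 °C
Reagents that add atoms: none
Why: Olefin cross-metathesis with 2-methylbut-2-ene should exchange the terminal CH2 for an isopropylidene group (C15 and its two methyls), the tetrasubstituted enoate being inert to the ruthenium carbene.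

Step 17
Reactants: 25 methyl (5S,6S)-5-bromo-6-[(3R,4S)-3-bromo-4,8-dimethyl-4-(triethylsilyloxy)non-7-en-1-yl]-2,6-dimethylcyclohex-1-ene-1-carboxylate
Product: 26 methyl (5S,6S)-5-bromo-6-{(3R,4S)-3-bromo-6-[(2S)-3,3-dimethyloxiran-2-yl]-4-methyl-4-(triethylsilyloxy)hexyl}-2,6-dimethylcyclohex-1-ene-1-carboxylate
Conditions: L-fructose-derived Shi ketone (enantiomer of the usual D-fructose ketone, 0.3 equiv), KHSO5 (as 2KHSO5·KHSO4·K2SO4), K2CO3, Bu4NHSO4, MeCN/dimethoxymethane/aq. Na2B4O7 buffer (pH 10.5), 0 °C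
Reagents that add atoms: potassium peroxymonosulfate, [K+].OOS([O-])(=O)=O
Why: Shi asymmetric epoxidation (chiral dioxirane, spiro transition state) with the L-fructose-derived ketone should give the 14S epoxide of the only electron-rich alkene, the D-fructose ketone being known to give the R epoxide at the CH carbon of such alkenes.

Step 18
Reactants: 26 methyl (5S,6S)-5-bromo-6-{(3R,4S)-3-bromo-6-[(2S)-3,3-dimethyloxiran-2-yl]-4-methyl-4-(triethylsilyloxy)hexyl}-2,6-dimethylcyclohex-1-ene-1-carboxylate
Product: 27 methyl (5S,6S)-5-bromo-6-[(3R,4S,7R)-3,7-dibromo-8-hydroxy-4,8-dimethyl-4-(triethylsilyloxy)nonyl]-2,6-dimethylcyclohex-1-ene-1-carboxylate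
Conditions: Li2NiBr4 (2 equiv, 0.4 M in THF), THF, 0 °C → rt
Reagents that add atoms: dilithium tetrabromonickelate, [Li+].[Li+].Br[Ni-2](Br)(Br)Br
Why: The soft, weakly acidic bromide source should open the epoxide by SN2 attack at the less substituted C14 with inversion (14S epoxide → 14R bromide), leaving the tertiary C15 oxygen as the free alcohol.

Step 19
Reactants: 27 methyl (5S,6S)-5-bromo-6-[(3R,4S,7R)-3,7-dibromo-8-hydroxy-4,8-dimethyl-4-(triethylsilyloxy)nonyl]-2,6-dimethylcyclohex-1-ene-1-carboxylate
Product: 28 (3R,6S,7R)-3,7-dibromo-9-[(1S,6S)-6-bromo-2-(hydroxymethyl)-1,3-dimethylcyclohex-2-en-1-yl]-2,6-dimethyl-6-(triethylsilyloxy)nonan-2-ol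
Conditions: i-Bu2AlH (4 equiv), CH2Cl2, −78 → −40 °C; aq. KNaC4H4O6
Reagents that add atoms: none
Why: With all oxidations and brominations finished, aluminium hydride reduction of the hindered enoate should reveal the C1 allylic alcohol, the cold aluminium alkoxide at C15 being too poor a nucleophile to displace the C14 bromide.

Step 20
Reactants: 28 (3R,6S,7R)-3,7-dibromo-9-[(1S,6S)-6-bromo-2-(hydroxymethyl)-1,3-dimethylcyclohex-2-en-1-yl]-2,6-dimethyl-6-(triethylsilyloxy)nonan-2-ol
Product: 29 {(5S,6S)-5-bromo-6-[(3R,4S,7R)-3,7-dibromo-8-hydroxy-4,8-dimethyl-4-(triethylsilyloxy)nonyl]-2,6-dimethylcyclohex-1-en-1-yl}methyl methyl carbonate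
Conditions: ClCO2Me (1.5 equiv), pyridine, CH2Cl2, 0 °C
Reagents that add atoms: methyl chloroformate, COC(Cl)=O
Why: Acylation with the chloroformate should take the primary allylic hydroxyl only, since the tertiary, β-brominated C15 hydroxyl does not react under these conditions.

Step 21
Reactants: 30 4-hydroxy-3-iodobenzoic acid
Product: 32 3-iodo-4-(triisopropylsilyloxy)benzoic acid, via bis-silyl compound 31 (not isolated)
Conditions: i-Pr3SiCl (2.3 equiv), imidazole, DMF, rt; then THF/H2O/AcOH, rt
Reagents that add atoms: chlorotriisopropylsilane, CC(C)[Si](Cl)(C(C)C)C(C)C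
Why: Silylation of both acidic hydroxyls followed by selective hydrolysis of the labile silyl ester should leave the robust aryl silyl ether and the free acid.

Step 22
Reactants: 32 3-iodo-4-(triisopropylsilyloxy)benzoic acid
Product: 33 3-(4,4,5,5-tetramethyl-1,3,2-dioxaborolan-2-yl)-4-(triisopropylsilyloxy)benzoic acid
Conditions: B2pin2, Pd(dppf)Cl2 (5 mol %), KOAc (4 equiv), 1,4-dioxane, 85 °C; work-up at pH 4
Reagents that add atoms: bis(pinacolato)diboron, CC1(C)OB(OC1(C)C)B1OC(C)(C)C(C)(C)O1
Why: Miyaura borylation of the aryl iodide should install the boronate before any allylic carbonate or alkyl bromide is present, so that no palladium step other than the macrocyclisation meets the terpenoid part.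

Step 23
Reactants: 29 {(5S,6S)-5-bromo-6-[(3R,4S,7R)-3,7-dibromo-8-hydroxy-4,8-dimethyl-4-(triethylsilyloxy)nonyl]-2,6-dimethylcyclohex-1-en-1-yl}methyl methyl carbonate; 33 3-(4,4,5,5-tetramethyl-1,3,2-dioxaborolan-2-yl)-4-(triisopropylsilyloxy)benzoic acid
Product: 36 macrocyclisation precursor, the C15 tertiary ester of 33 with 29 ((6S,7S,10R,11S,14R); C1 methyl carbonate, ortho pinacolboronate, phenol triisopropylsilyl ether, C11 triethylsilyl ether), via acid chloride 34 (not isolated), via aroyl triflate 35 (not isolated)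
Conditions: 33, Me2C=C(Cl)NMe2, CH2Cl2, 0 °C → rt; AgOTf, CH2Cl2, −20 °C, filtered from AgCl; then 29, 2,6-di-tert-butyl-4-methylpyridine, CH2Cl2, −78 → −20 °C
Reagents that add atoms: none
Why: Acylation of the hindered tertiary alcohol by a preformed aroyl triflate (the benzoyl triflate method for tertiary hydroxyls) should form the C15 ester without an alkoxide that would close onto C14, and filtering off the silver salt first keeps silver ion away from the alkyl bromides.

Step 24
Reactants: 36 macrocyclisation precursor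
Product: 37 macrocycle, the target as its phenol triisopropylsilyl ether and C11 triethylsilyl ether
Conditions: Pd(PPh3)4 (20 mol %), degassed THF, 60 °C, syringe-pump addition of 36 over 12 h to 1 mM
Reagents that add atoms: none
Why: Zerovalent palladium should ionise the C1 methyl carbonate with loss of CO2 to a π-allyl (C1–C2–C3) palladium methoxide, the methoxide bridges to the ortho boronate, the aryl group passes to palladium and reductive elimination forms the aryl–C1 bond. The closest known reaction type is the palladium-catalysed Suzuki–Miyaura coupling of allylic carbonates with arylboron reagents without added base, run here intramolecularly as in Suzuki macrocyclisations. The 16-membered ring closes end to end by C(sp2)–C(sp3) reductive elimination from an aryl(allyl)palladium macrocycle, and slow addition to high dilution should favour this over oligomer formation. No stereocentre is formed or touched, since C6, C7, C10, C11 and C14 are remote from palladium and the C2=C3 alkene returns to its ring position. The step needs coupling at the primary C1 and not at the fully substituted C3 terminus, which the ring substitution at C3 and the quaternary C7 beside C2 secure sterically, and it needs the three secondary alkyl bromides to survive, which holds because Pd(PPh3)4 does not insert into unactivated secondary C–Br bonds at this temperature. The tertiary triethylsilyl ether keeps the C11 oxygen from closing onto C10, and the triisopropylsilyl aryl ether should withstand the methoxide released from the carbonate, so no phenoxide competes by O-allylation.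

Step 25
Reactants: 37 macrocycle
Product: 38 CNP0153321.1, (6S,7S,10R,11S,14R)-configured target
Conditions: HF·pyridine, pyridine, THF, 0 °C → rt
Reagents that add atoms: none
Why: Fluoride-mediated desilylation under buffered acidic conditions should remove both silyl ethers without forming an alkoxide next to C10–Br and without harming the tertiary ester or the alkyl bromides.

**Compound list**

1 | 2-methylcyclohexane-1,3-dione | CC1C(=O)CCCC1=O | starting material
2 | allyl bromide (3-bromoprop-1-ene) | C=CCBr | starting material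
3 | 2-allyl-2-methylcyclohexane-1,3-dione | C=CCC1(C)C(=O)CCCC1=O | intermediate
4 | (2R,3R)-2-allyl-3-hydroxy-2-methylcyclohexan-1-one (OH cis to allyl) | C=CC[C@]1(C)[C@H](O)CCCC1=O | intermediate
5 | (2S,3S)-2-allyl-3-bromo-2-methylcyclohexan-1-one (Br cis to methyl) | C=CC[C@]1(C)[C@@H](Br)CCCC1=O | intermediate
6 | lithium (5S,6S)-6-allyl-5-bromo-6-methylcyclohex-1-en-1-olate (enolate of 5) | C=CC[C@]1(C)[C@@H](Br)CCC=C1O[Li] | intermediate
7 | (2S,3S)-2-allyl-3-bromo-2,6-dimethylcyclohexan-1-one (both C6 epimers) | C=CC[C@]1(C)[C@@H](Br)CCC(C)C1=O | intermediate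
8 | potassium (5S,6S)-6-allyl-5-bromo-2,6-dimethylcyclohex-1-en-1-olate (enolate of 7) | C=CC[C@]1(C)[C@@H](Br)CCC(C)=C1O[K] | intermediate
9 | (5S,6S)-6-allyl-5-bromo-2,6-dimethylcyclohex-1-en-1-yl trifluoromethanesulfonate | C=CC[C@]1(C)[C@@H](Br)CCC(C)=C1OS(=O)(=O)C(F)(F)F | intermediate
10 | 9-{3-[(1S,6S)-6-bromo-1,3-dimethyl-2-(trifluoromethanesulfonyloxy)cyclohex-2-en-1-yl]propyl}-9-borabicyclo[3.3.1]nonane | B1(CCC[C@]3(C)[C@@H](Br)CCC(C)=C3OS(=O)(=O)C(F)(F)F)C2CCCC1CCC2 | intermediate
11 | (5S,6S)-5-bromo-6-(3-hydroxypropyl)-2,6-dimethylcyclohex-1-en-1-yl trifluoromethanesulfonate | OCCC[C@]1(C)[C@@H](Br)CCC(C)=C1OS(=O)(=O)C(F)(F)F | intermediate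
12 | (5S,6S)-5-bromo-2,6-dimethyl-6-(3-oxopropyl)cyclohex-1-en-1-yl trifluoromethanesulfonate | O=CCC[C@]1(C)[C@@H](Br)CCC(C)=C1OS(=O)(=O)C(F)(F)F | intermediate
13 | ethyl 2-(triphenylphosphoranylidene)propanoate | CCOC(=O)C(C)=P(c1ccccc1)(c1ccccc1)c1ccccc1 | starting material
14 | ethyl (E)-5-[(1S,6S)-6-bromo-1,3-dimethyl-2-(trifluoromethanesulfonyloxy)cyclohex-2-en-1-yl]-2-methylpent-2-enoate | CCOC(=O)/C(C)=C/CC[C@]1(C)[C@@H](Br)CCC(C)=C1OS(=O)(=O)C(F)(F)F | intermediate
15 | (5S,6S)-5-bromo-6-[(E)-5-hydroxy-4-methylpent-3-en-1-yl]-2,6-dimethylcyclohex-1-en-1-yl trifluoromethanesulfonate | OC/C(C)=C/CC[C@]1(C)[C@@H](Br)CCC(C)=C1OS(=O)(=O)C(F)(F)F | intermediate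
16 | methyl (5S,6S)-5-bromo-6-[(E)-5-hydroxy-4-methylpent-3-en-1-yl]-2,6-dimethylcyclohex-1-ene-1-carboxylate | OC/C(C)=C/CC[C@]1(C)[C@@H](Br)CCC(C)=C1C(=O)OC | intermediate
17 | methyl (5S,6S)-5-bromo-6-{2-[(2S,3S)-3-(hydroxymethyl)-3-methyloxiran-2-yl]ethyl}-2,6-dimethylcyclohex-1-ene-1-carboxylate | OC[C@]2(C)O[C@H]2CC[C@]1(C)[C@@H](Br)CCC(C)=C1C(=O)OC | intermediate
18 | methyl (5S,6S)-5-bromo-6-[(3R,4S)-3-bromo-4,5-dihydroxy-4-methylpentyl]-2,6-dimethylcyclohex-1-ene-1-carboxylate | OC[C@](C)(O)[C@H](Br)CC[C@]1(C)[C@@H](Br)CCC(C)=C1C(=O)OC | intermediate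
19 | primary (C12) trifluoromethanesulfonate of 18 | FC(F)(F)S(=O)(=O)OC[C@](C)(O)[C@H](Br)CC[C@]1(C)[C@@H](Br)CCC(C)=C1C(=O)OC | intermediate
20 | methyl (5S,6S)-5-bromo-6-{(3R)-3-bromo-3-[(2S)-2-methyloxiran-2-yl]propyl}-2,6-dimethylcyclohex-1-ene-1-carboxylate | C1O[C@]1(C)[C@H](Br)CC[C@]2(C)[C@@H](Br)CCC(C)=C2C(=O)OC | intermediate
21 | allylmagnesium bromide | C=CC[Mg]Br | starting material
22 | methyl (5S,6S)-5-bromo-6-[(3R,4S)-3-bromo-4-hydroxy-4-methyloct-7-en-1-yl]-2,6-dimethylcyclohex-1-ene-1-carboxylate | C=CCC[C@](C)(O)[C@H](Br)CC[C@]1(C)[C@@H](Br)CCC(C)=C1C(=O)OC | intermediate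
23 | methyl (5S,6S)-5-bromo-6-[(3R,4S)-3-bromo-4-methyl-4-(triethylsilyloxy)oct-7-en-1-yl]-2,6-dimethylcyclohex-1-ene-1-carboxylate | C=CCC[C@](C)(O[Si](CC)(CC)CC)[C@H](Br)CC[C@]1(C)[C@@H](Br)CCC(C)=C1C(=O)OC | intermediate
24 | 2-methylbut-2-ene | CC=C(C)C | starting material
25 | methyl (5S,6S)-5-bromo-6-[(3R,4S)-3-bromo-4,8-dimethyl-4-(triethylsilyloxy)non-7-en-1-yl]-2,6-dimethylcyclohex-1-ene-1-carboxylate | CC(C)=CCC[C@](C)(O[Si](CC)(CC)CC)[C@H](Br)CC[C@]1(C)[C@@H](Br)CCC(C)=C1C(=O)OC | intermediate
26 | methyl (5S,6S)-5-bromo-6-{(3R,4S)-3-bromo-6-[(2S)-3,3-dimethyloxiran-2-yl]-4-methyl-4-(triethylsilyloxy)hexyl}-2,6-dimethylcyclohex-1-ene-1-carboxylate | CC1(C)O[C@H]1CC[C@](C)(O[Si](CC)(CC)CC)[C@H](Br)CC[C@]2(C)[C@@H](Br)CCC(C)=C2C(=O)OC | intermediate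
27 | methyl (5S,6S)-5-bromo-6-[(3R,4S,7R)-3,7-dibromo-8-hydroxy-4,8-dimethyl-4-(triethylsilyloxy)nonyl]-2,6-dimethylcyclohex-1-ene-1-carboxylate | CC(C)(O)[C@H](Br)CC[C@](C)(O[Si](CC)(CC)CC)[C@H](Br)CC[C@]1(C)[C@@H](Br)CCC(C)=C1C(=O)OC | intermediate
28 | (3R,6S,7R)-3,7-dibromo-9-[(1S,6S)-6-bromo-2-(hydroxymethyl)-1,3-dimethylcyclohex-2-en-1-yl]-2,6-dimethyl-6-(triethylsilyloxy)nonan-2-ol | CC(C)(O)[C@H](Br)CC[C@](C)(O[Si](CC)(CC)CC)[C@H](Br)CC[C@]1(C)[C@@H](Br)CCC(C)=C1CO | intermediate
29 | {(5S,6S)-5-bromo-6-[(3R,4S,7R)-3,7-dibromo-8-hydroxy-4,8-dimethyl-4-(triethylsilyloxy)nonyl]-2,6-dimethylcyclohex-1-en-1-yl}methyl methyl carbonate | CC(C)(O)[C@H](Br)CC[C@](C)(O[Si](CC)(CC)CC)[C@H](Br)CC[C@]1(C)[C@@H](Br)CCC(C)=C1COC(=O)OC | intermediate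
30 | 4-hydroxy-3-iodobenzoic acid | OC(=O)c1ccc(O)c(I)c1 | starting material
31 | triisopropylsilyl 3-iodo-4-(triisopropylsilyloxy)benzoate | CC(C)[Si](C(C)C)(C(C)C)OC(=O)c1ccc(O[Si](C(C)C)(C(C)C)C(C)C)c(I)c1 | intermediate
32 | 3-iodo-4-(triisopropylsilyloxy)benzoic acid | OC(=O)c1ccc(O[Si](C(C)C)(C(C)C)C(C)C)c(I)c1 | intermediate
33 | 3-(4,4,5,5-tetramethyl-1,3,2-dioxaborolan-2-yl)-4-(triisopropylsilyloxy)benzoic acid | OC(=O)c1ccc(O[Si](C(C)C)(C(C)C)C(C)C)c(c1)B1OC(C)(C)C(C)(C)O1 | intermediate
34 | 3-(4,4,5,5-tetramethyl-1,3,2-dioxaborolan-2-yl)-4-(triisopropylsilyloxy)benzoyl chloride | ClC(=O)c1ccc(O[Si](C(C)C)(C(C)C)C(C)C)c(c1)B1OC(C)(C)C(C)(C)O1 | intermediate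
35 | 3-(4,4,5,5-tetramethyl-1,3,2-dioxaborolan-2-yl)-4-(triisopropylsilyloxy)benzoyl trifluoromethanesulfonate | FC(F)(F)S(=O)(=O)OC(=O)c1ccc(O[Si](C(C)C)(C(C)C)C(C)C)c(c1)B1OC(C)(C)C(C)(C)O1 | intermediate
36 | macrocyclisation precursor: (6S,7S,10R,11S,14R) C15 ester of 33 carrying the C1 methyl carbonate, ortho pinacolboronate, phenol triisopropylsilyl ether and C11 triethylsilyl ether | CC1(C)OB(OC1(C)C)c1cc(ccc1O[Si](C(C)C)(C(C)C)C(C)C)C(=O)OC(C)(C)[C@H](Br)CC[C@](C)(O[Si](CC)(CC)CC)[C@H](Br)CC[C@]1(C)[C@@H](Br)CCC(C)=C1COC(=O)OC | intermediate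
37 | macrocycle: target as its phenol triisopropylsilyl ether and C11 triethylsilyl ether | CC1=C2Cc3cc(ccc3O[Si](C(C)C)(C(C)C)C(C)C)C(=O)OC(C)(C)[C@H](Br)CC[C@](C)(O[Si](CC)(CC)CC)[C@H](Br)CC[C@]2(C)[C@@H](Br)CC1 | intermediate
38 | CNP0153321.1, (6S,7S,10R,11S,14R)-tribromo macrolide | CC1=C2Cc3cc(ccc3O)C(=O)OC(C)(C)[C@H](Br)CC[C@](C)(O)[C@H](Br)CC[C@]2(C)[C@@H](Br)CC1 | target

**Step count and risks**

Total step count: 25 (steps 1–20 on the terpenoid line, 21–22 on the aryl acid, 23–25 after convergence). Longest linear sequence: 23 steps (1–20, then 23, 24, 25).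

Steps most likely to fail:

1. Step 24. Transmetalation from the hindered pinacolboronate without added base may be slower than β-hydride loss from the π-allyl complex (diene formation) or than intermolecular coupling. The fallback replaces boron by tin; it sets out from 32 and 29 and returns at 37. Iodine–magnesium exchange on 32 (i-PrMgCl·LiCl, 2 equiv, THF, −30 °C) and quenching with Me3SnCl would give 4-(triisopropylsilyloxy)-3-(trimethylstannyl)benzoic acid F1. The chloroenamine Me2C=C(Cl)NMe2 would turn this into 4-(triisopropylsilyloxy)-3-(trimethylstannyl)benzoyl chloride F2, which is joined to 29 (DMAP, Et3N, CH2Cl2, 40 °C; no acylium conditions, which would cleave the aryl–tin bond) to give the stannyl ester precursor F3. F3 is then cyclised by a Stille coupling of the allylic carbonate with the arylstannane (Pd2(dba)3, tri(2-furyl)phosphine, LiCl, N-methylpyrrolidone, 50 °C, high dilution). Tin transmetalates under neutral conditions without alkoxide activation, and the product is 37.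

2. Step 3. Displacement at a secondary carbon beside the quaternary centre is slow, so E2 loss toward C4 or a 1,2-shift from the alkoxyphosphonium ion may outrun substitution. The fallback is a bromonium-triggered semipinacol rearrangement; it sets out from 21 and returns at 5. 21 and B(OiPr)3 would give allyldiisopropoxyborane F4. F4 adds 1,2 to purchased 2-methylcyclohex-2-en-1-one under catalysis by the enantiomer of 3,3'-dibromo-1,1'-bi-2-naphthol that leads to (S)-1-allyl-2-methylcyclohex-2-en-1-ol F5. N-Bromosuccinimide (CH2Cl2, −40 °C) then forms the bromonium ion on the ring alkene and the allyl group migrates from the carbinol carbon to the methyl-bearing carbon anti to bromine. Bromine and the quaternary centre are thus set together with the relative and absolute configuration of 5, and no substitution at a neopentyl-type carbon is needed.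

3. Step 18. Bromide may open the epoxide at the tertiary C15 through a borderline ionising pathway, or the Lewis-acidic nickel salt may induce a hydride shift to the C14 ketone. The fallback is electrophilic bromohydroxylation; it sets out from 25, bypasses 26 and returns at 27. N-Bromosuccinimide in THF/water at 0 °C adds bromine to C14 and water to C15 with Markovnikov regiochemistry that does not depend on where a nucleophile attacks an epoxide, and the silylated C11 oxygen cannot intervene. There is no facial control at this remote alkene, so 27 would form together with its 14S epimer F6 and would be separated by chromatography.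

**Further compounds**

F1 | step 24 | 4-(triisopropylsilyloxy)-3-(trimethylstannyl)benzoic acid | OC(=O)c1ccc(O[Si](C(C)C)(C(C)C)C(C)C)c(c1)[Sn](C)(C)C
F2 | step 24 | 4-(triisopropylsilyloxy)-3-(trimethylstannyl)benzoyl chloride | ClC(=O)c1ccc(O[Si](C(C)C)(C(C)C)C(C)C)c(c1)[Sn](C)(C)C
F3 | step 24 | stannyl ester precursor: analogue of 36 with trimethylstannyl in place of the pinacolboronate | C[Sn](C)(C)c1cc(ccc1O[Si](C(C)C)(C(C)C)C(C)C)C(=O)OC(C)(C)[C@H](Br)CC[C@](C)(O[Si](CC)(CC)CC)[C@H](Br)CC[C@]1(C)[C@@H](Br)CCC(C)=C1COC(=O)OC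
F4 | step 3 | allyldiisopropoxyborane | C=CCB(OC(C)C)OC(C)C
F5 | step 3 | (S)-1-allyl-2-methylcyclohex-2-en-1-ol | C=CC[C@@]1(O)CCCC=C1C
F6 | step 18 | 14S epimer of 27 | CC(C)(O)[C@@H](Br)CC[C@](C)(O[Si](CC)(CC)CC)[C@H](Br)CC[C@]1(C)[C@@H](Br)CCC(C)=C1C(=O)OC
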